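| flask | solid substrate | remark | time |
|---|---|---|---|
| winter | 2.8 mM | run made earlier |  |
| midnight | 6.5 mM | run made earlier |  |
| dusk | 9.1 mM | run made earlier |  |
| gamma | 4.0 mM |  | 2.5 h |
| epsilon | 11 mM |  | 8.0 h |

- winter (time / h: target / %): 0.833: 1.8; 1.50: 5.5; 2.50: 11.2; 3.00: 15.1; 4.00: 21.8
- midnight (time / h: target / %): 0.833: 0.7; 1.50: 2.2; 2.50: 5.1; 3.00: 6.3; 4.00: 9.2
- dusk (time / h: target / %): 0.333: 0; 0.667: 0.7; 1.00: 0; 2.00: 2.1; 4.00: 6.3

(each reading ± 0.3 percentage points)

- at the start none of the solid substrate is in solution
- what has only dissolved of solid substrate counts as not reacted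
- a reading or a percentage of target counts all its forms, free or not

- the winner by amount of target, in percent of the solid substrate charged; "neither" if no more than 2 percentage points parts them (gamma / epsilon / neither)
- how much target is there at the end, in percent of the solid substrate charged: gamma
- how much target is there at the end, in percent of the solid substrate charged: epsilon

At 4.00 h I turned the percentages into concentrations and read c(target) = 0.610 mM in winter, 0.598 mM in midnight and 0.573 mM in dusk. From winter to dusk the charge grew by a factor of 3.25, but c(target) changed by a factor of 0.939. So I reckoned in concentration and asked how fast it rose.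

Winter rose at 0.198 mM h⁻¹ from 2.50 h to 4.00 h, and midnight read 0.178 mM h⁻¹ over the same stretch. I took the winter reading as the charge-free climb: the rise of c(target) per hour on the straight late stretch, a pseudo-zero-order rate.

Gamma stopped at a time that winter and midnight had read, and its charge lay between theirs. Their mean c(target) there, 0.323 mM, gave gamma 8.06%. For epsilon I started from dusk at 4.00 h and added the climb up to 8.0 h, which gave 1.36 mM, or 12.4%. That end lay twice as late as the last reading, so it was an extrapolation. Both shares stood below the 21.8% that winter reached while still climbing straight. My share for epsilon stood above my share for gamma by more than the margin of 2 percentage points, so I named epsilon.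

The forecast also named epsilon, with 7.9% for gamma and 12.4% for epsilon, on the ground that "Formation is therefore independent of charge". My gamma stood slightly higher than its figure.

The flasks gave 7.96% in gamma and 12.7% in epsilon, so the winner was epsilon.

    target ⇌ isomer of the product (k = 6.00 × 10⁻⁵ s⁻¹)
    crystals ⇌ target, rate k2*(cs2 - [target]) while solid is left; crystals form when [target] > cs2 (solubility = 3.80 mM, k = 6.90 × 10⁻⁴ s⁻¹)
    solid substrate ⇌ starting material, rate k3*(cs3 - [starting material]) while solid is left; crystals form when [starting material] > cs3 (solubility = 3.80 mM, k = 2.40 × 10⁻⁵ s⁻¹)
    starting material ⇌ target (K = 13.0, k = 1.70 × 10⁻⁴ s⁻¹)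
    starting material ⇌ isomer of the product (K = 5.30, k = 6.30 × 10⁻⁵ s⁻¹)

At 8.00 h epsilon still held 78.3% as solid substrate, and starting material was being made 1.05 times as fast as it was used up, each step taken net. The same climb, carried to a flask like epsilon but charged with 27 mM, gives 5.06% at 8.00 h, and that flask held 5.17%.

All runs are simulated on assumed constants; scatter was added.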